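Both end rings derive from one achiral block, 2,2,4-trimethylcyclohexane-1,3-dione, and are joined to crocetindialdehyde by two Wittig reactions (C15 + C20 + C15). The dione is built in one [3+3] annulation from the pyrrolidine enamine of 3-methylbutan-2-one (C1–C3 and the gem-dimethyl group, carotenoid numbering) and methacryloyl chloride (C4–C6 and the C5 methyl), which forms C3–C4 and C1–C6. The step exploits the quaternary C1 of ring A lying between C2 and C6, both of which can be carbonyl carbons: the C2 carbonyl becomes an exocyclic enal whose enantiodivergent organocatalytic reduction sets 2R (ring A) and 2'S (ring B), and the C6 carbonyl brings in C7 through its enol triflate.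

Key step: step 1

Remark: ring atoms carry carotenoid numbers (C1 gem-dimethyl carbon, C2 stereocentre, C3 and C4 methylenes, C5 methyl-bearing carbon, C6 chain-bearing carbon, C7 first chain carbon); crocetindialdehyde 22 and both antipodes of the imidazolidinone catalyst are taken as commercial; 4 and 6 are racemic at the CHMe carbon, which becomes sp2 in step 3, and the exocyclic alkenes of 6 to 9 are drawn as the expected major E isomers.

Step 1
Reactants: 1 3-methylbutan-2-one; 2 methacryloyl chloride
Product: 4 2,2,4-trimethylcyclohexane-1,3-dione (racemic at the CHMe carbon), via enamine 3 (not isolated)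
Conditions: pyrrolidine (1.2 equiv), TsOH (cat.), 4 Å molecular sieves, toluene, rt; then 2 (slow addition), toluene, 0 °C → reflux; then AcOH/NaOAc/H2O, 60 °C
Reagents that add atoms: water O
Why: Enamine 3 is N-acylated by 2 and the N-acyl enammonium ion undergoes a [3,3]-sigmatropic shift that joins the enamine CH2 carbon (C3) to the β-carbon of the acryloyl unit (C4) and leaves a ketene tethered to an iminium ion; the iminium ion tautomerises to the enamine on the isopropyl side, whose methine carbon (C1) C-acylates the ketene carbon (C6), which closes the ring and creates the quaternary centre, and aqueous hydrolysis then releases the dione. The closest known reaction type is the [3+3] α,α′-annulation of ketone enamines with α,β-unsaturated acid chlorides, which gives cyclohexane-1,3-diones from acyclic ketones and bridged bicyclic diones from cyclic ketones. The six-membered ring closes by 6-exo attack of an endocyclic enamine carbon on the ketene carbonyl, the only alternative closure from the other α-carbon being a four-membered ring. The single stereocentre formed (the CHMe carbon) is not controlled and is erased in step 3. The step needs the first C–C bond to start from the methyl carbon and not from the methine carbon of the ketone, which the strong preference of this branched methyl ketone for the less substituted enamine secures, and it needs sigmatropic transfer to outrun direct C-acylation of the enamine, which is favoured by slow addition of 2 to 3 in a non-polar solvent at reflux.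

Step 2
Reactants: 4 2,2,4-trimethylcyclohexane-1,3-dione; 5 diethyl (cyanomethyl)phosphonate
Product: 6 (2E)-2-(2,2,4-trimethyl-3-oxocyclohexylidene)acetonitrile
Conditions: NaH (1.0 equiv), 5 (1.1 equiv), THF, 0 °C → reflux
Reagents that add atoms: none
Why: Horner–Wadsworth–Emmons olefination should take place only at the carbonyl flanked by CH2 (C2), because the other carbonyl (C6) sits between the quaternary carbon and the CHMe carbon and is as unreactive as a 2,2,6-trisubstituted cyclohexanone, and the nitrile is expected to lie anti to the quaternary carbon (E), a Z component being tolerated because steps 6 and 9 are stereoconvergent.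

Step 3
Reactants: 6 (2E)-2-(2,2,4-trimethyl-3-oxocyclohexylidene)acetonitrile
Product: 7 (5E)-5-(cyanomethylidene)-2,6,6-trimethylcyclohex-1-en-1-yl trifluoromethanesulfonate
Conditions: Tf2O, 2,6-di-tert-butyl-4-methylpyridine, CH2Cl2, 0 °C → rt
Reagents that add atoms: trifluoromethanesulfonic anhydride O=S(=O)(OS(=O)(=O)C(F)(F)F)C(F)(F)F
Why: Electrophilic enol triflation of the hindered ketone under non-basic conditions can enolise only toward the CHMe carbon (the other α-carbon is quaternary), so a single tetrasubstituted enol triflate is expected, the racemic stereocentre is erased and γ-deprotonation of the unsaturated nitrile by a strong base is avoided.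

Step 4
Reactants: 7 (5E)-5-(cyanomethylidene)-2,6,6-trimethylcyclohex-1-en-1-yl trifluoromethanesulfonate
Product: 8 methyl (5E)-5-(cyanomethylidene)-2,6,6-trimethylcyclohex-1-ene-1-carboxylate
Conditions: Pd(OAc)2 (5 mol %), 1,3-bis(diphenylphosphino)propane, CO (1 atm), Et3N, MeOH/DMF, 65 °C
Reagents that add atoms: carbon monoxide [C-]#[O+]; methanol CO
Why: Palladium-catalysed alkoxycarbonylation of the enol triflate (oxidative addition, CO insertion, methanolysis of the acyl palladium species) introduces C7 at the ester level without touching the conjugated nitrile.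

Step 5
Reactants: 8 methyl (5E)-5-(cyanomethylidene)-2,6,6-trimethylcyclohex-1-ene-1-carboxylate
Product: 9 (2E)-2-[3-(hydroxymethyl)-2,2,4-trimethylcyclohex-3-en-1-ylidene]acetaldehyde
Conditions: i-Bu2AlH (3.5 equiv), CH2Cl2, −78 → −20 °C; then aq. potassium sodium tartrate, then dilute aq. AcOH
Reagents that add atoms: water O
Why: i-Bu2AlH reduces the hindered conjugated ester to the primary allylic alcohol and adds once to the nitrile to give an N-aluminio aldimine that is hydrolysed to the enal on work-up (ester 1,2-reduction and partial nitrile reduction).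

Step 6
Reactants: 9 (2E)-2-[3-(hydroxymethyl)-2,2,4-trimethylcyclohex-3-en-1-ylidene]acetaldehyde
Product: 10 2-[(1R)-3-(hydroxymethyl)-2,2,4-trimethylcyclohex-3-en-1-yl]acetaldehyde
Conditions: (S)-2-tert-butyl-3-methylimidazolidin-4-one trifluoroacetate (20 mol %), Hantzsch ester (diethyl 2,6-dimethyl-1,4-dihydropyridine-3,5-dicarboxylate, 1.2 equiv), CHCl3, −30 °C
Reagents that add atoms: none
Why: Iminium-catalysed transfer hydrogenation from the Hantzsch ester, in which the E and Z iminium ions are expected to interconvert through the dienamine faster than hydride transfer, the reactive isomer places the quaternary C1 anti to the iminium carbon and hydride is delivered to C2 on the face away from the tert-butyl group of the (S)-catalyst, which by the accepted model for β,β-disubstituted enals sets (R) at C2, while the tetrasubstituted ring alkene cannot form an iminium ion and stays.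

Step 7
Reactants: 10 2-[(1R)-3-(hydroxymethyl)-2,2,4-trimethylcyclohex-3-en-1-yl]acetaldehyde; 11 triphenyl(propan-2-yl)phosphonium iodide
Product: 12 [(5R)-2,6,6-trimethyl-5-(3-methylbut-2-en-1-yl)cyclohex-1-en-1-yl]methanol
Conditions: 11 (2.3 equiv), n-BuLi, THF, 0 °C; then 10, −78 °C → rt
Reagents that add atoms: none
Why: Wittig olefination with the non-stabilised isopropylidene ylide builds the prenyl group, the extra ylide serving as base for the free hydroxyl, and the stereocentre, which is β to the aldehyde, is not epimerisable.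

Step 8
Reactants: 12 [(5R)-2,6,6-trimethyl-5-(3-methylbut-2-en-1-yl)cyclohex-1-en-1-yl]methanol
Product: 14 {[(5R)-2,6,6-trimethyl-5-(3-methylbut-2-en-1-yl)cyclohex-1-en-1-yl]methyl}(triphenyl)phosphonium bromide, via allylic bromide 13 (not isolated)
Conditions: CBr4 (1.2 equiv), PPh3 (2.3 equiv), CH2Cl2, 0 °C → rt, then 40 °C
Reagents that add atoms: triphenylphosphine c1ccc(cc1)P(c1ccccc1)c1ccccc1; tetrabromomethane BrC(Br)(Br)Br
Why: Appel bromination of the primary allylic alcohol followed in the same flask by SN2 quaternisation of triphenylphosphine gives the Wittig salt under neutral conditions that leave the prenyl alkene and the stereocentre untouched.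

Step 9
Reactants: 9 (2E)-2-[3-(hydroxymethyl)-2,2,4-trimethylcyclohex-3-en-1-ylidene]acetaldehyde
Product: 15 2-[(1S)-3-(hydroxymethyl)-2,2,4-trimethylcyclohex-3-en-1-yl]acetaldehyde
Conditions: (R)-2-tert-butyl-3-methylimidazolidin-4-one trifluoroacetate (20 mol %), Hantzsch ester (1.2 equiv), CHCl3, −30 °C
Reagents that add atoms: none
Why: Same iminium-catalysed transfer hydrogenation as in step 6 with the mirror-image catalyst, which should deliver hydride to the opposite face of C2 and set (S).

Step 10
Reactants: 15 2-[(1S)-3-(hydroxymethyl)-2,2,4-trimethylcyclohex-3-en-1-yl]acetaldehyde; 16 methyl(triphenyl)phosphonium bromide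
Product: 17 [(5S)-2,6,6-trimethyl-5-(prop-2-en-1-yl)cyclohex-1-en-1-yl]methanol
Conditions: 16 (2.3 equiv), KOt-Bu, THF, 0 °C → rt
Reagents that add atoms: none
Why: Wittig methylenation of the aldehyde gives the terminal alkene needed for cross-metathesis and leaves the β-stereocentre unaffected.

Step 11
Reactants: 17 [(5S)-2,6,6-trimethyl-5-(prop-2-en-1-yl)cyclohex-1-en-1-yl]methanol; 18 2-methylidenepropane-1,3-diyl diacetate
Product: 19 2-{2-[(1S)-3-(hydroxymethyl)-2,2,4-trimethylcyclohex-3-en-1-yl]ethylidene}propane-1,3-diyl diacetate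
Conditions: second-generation Hoveyda–Grubbs catalyst (5 mol %), 18 (5 equiv), CH2Cl2, 40 °C
Reagents that add atoms: none
Why: Olefin cross-metathesis of the terminal alkene with an excess of the symmetrical 1,1-disubstituted partner gives the trisubstituted alkene without an E/Z question because the two geminal groups are identical, and the tetrasubstituted ring alkene is inert to the ruthenium carbene.

Step 12
Reactants: 19 2-{2-[(1S)-3-(hydroxymethyl)-2,2,4-trimethylcyclohex-3-en-1-yl]ethylidene}propane-1,3-diyl diacetate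
Product: 21 ({(5S)-5-[4-acetoxy-3-(acetoxymethyl)but-2-en-1-yl]-2,6,6-trimethylcyclohex-1-en-1-yl}methyl)(triphenyl)phosphonium bromide, via allylic bromide 20 (not isolated)
Conditions: CBr4 (1.2 equiv), PPh3 (2.3 equiv), CH2Cl2, 0 °C → rt, then 40 °C
Reagents that add atoms: triphenylphosphine c1ccc(cc1)P(c1ccccc1)c1ccccc1; tetrabromomethane BrC(Br)(Br)Br
Why: Appel bromination and SN2 quaternisation as in step 8, the primary allylic acetates being inert to triphenylphosphine in the absence of a palladium catalyst.

Step 13
Reactants: 14 {[(5R)-2,6,6-trimethyl-5-(3-methylbut-2-en-1-yl)cyclohex-1-en-1-yl]methyl}(triphenyl)phosphonium bromide; 22 crocetindialdehyde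
Product: 23 (2R)-2-(3-methylbut-2-en-1-yl)-8'-apo-β-caroten-8'-al (all-E)
Conditions: 22 (3 equiv), NaOMe, CH2Cl2/MeOH, 0 °C → rt; then heptane, 80 °C (equilibration to all-E)
Reagents that add atoms: none
Why: Wittig olefination of the allylic ylide from 14 with an excess of the symmetrical dialdehyde favours mono-olefination, and the new C7=C8 bond is expected to settle as E on thermal equilibration because the Z form is strongly hindered by the ring methyl groups.

Step 14
Reactants: 23 (2R)-2-(3-methylbut-2-en-1-yl)-8'-apo-β-caroten-8'-al; 21 ({(5S)-5-[4-acetoxy-3-(acetoxymethyl)but-2-en-1-yl]-2,6,6-trimethylcyclohex-1-en-1-yl}methyl)(triphenyl)phosphonium bromide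
Product: 25 (2R,2'S)-2'-[4-hydroxy-3-(hydroxymethyl)but-2-en-1-yl]-2-(3-methylbut-2-en-1-yl)-β,β-carotene (all-E), via carotenoid diacetate 24 (not isolated)
Conditions: NaOMe (6 equiv), CH2Cl2/MeOH, 0 °C → rt; then heptane, 80 °C and crystallisation (all-E)
Reagents that add atoms: none
Why: The second Wittig olefination forms C7'=C8' (E after thermal equilibration) and the excess methoxide removes both acetates by Zemplén transesterification in the same flask, leaving both C2 stereocentres untouched.

Compound list
1 | 3-methylbutan-2-one | CC(=O)C(C)C | starting material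
2 | methacryloyl chloride (2-methylprop-2-enoyl chloride) | C=C(C)C(=O)Cl | starting material
3 | 1-(3-methylbut-1-en-2-yl)pyrrolidine | C=C(C(C)C)N1CCCC1 | intermediate
4 | 2,2,4-trimethylcyclohexane-1,3-dione (racemic) | CC1CCC(=O)C(C)(C)C1=O | intermediate
5 | diethyl (cyanomethyl)phosphonate | CCOP(=O)(CC#N)OCC | starting material
6 | (2E)-2-(2,2,4-trimethyl-3-oxocyclohexylidene)acetonitrile (racemic) | N#C/C=C1/C(C)(C)C(=O)C(C)CC1 | intermediate
7 | (5E)-5-(cyanomethylidene)-2,6,6-trimethylcyclohex-1-en-1-yl trifluoromethanesulfonate | N#C/C=C1/C(C)(C)C(OS(=O)(=O)C(F)(F)F)=C(C)CC1 | intermediate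
8 | methyl (5E)-5-(cyanomethylidene)-2,6,6-trimethylcyclohex-1-ene-1-carboxylate | N#C/C=C1/C(C)(C)C(C(=O)OC)=C(C)CC1 | intermediate
9 | (2E)-2-[3-(hydroxymethyl)-2,2,4-trimethylcyclohex-3-en-1-ylidene]acetaldehyde | O=C/C=C1/C(C)(C)C(CO)=C(C)CC1 | intermediate
10 | 2-[(1R)-3-(hydroxymethyl)-2,2,4-trimethylcyclohex-3-en-1-yl]acetaldehyde | O=CC[C@H]1CCC(C)=C(CO)C1(C)C | intermediate
11 | triphenyl(propan-2-yl)phosphonium iodide | CC(C)[P+](c1ccccc1)(c1ccccc1)c1ccccc1.[I-] | starting material
12 | [(5R)-2,6,6-trimethyl-5-(3-methylbut-2-en-1-yl)cyclohex-1-en-1-yl]methanol | CC(C)=CC[C@H]1CCC(C)=C(CO)C1(C)C | intermediate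
13 | (5R)-1-(bromomethyl)-2,6,6-trimethyl-5-(3-methylbut-2-en-1-yl)cyclohex-1-ene | CC(C)=CC[C@H]1CCC(C)=C(CBr)C1(C)C | intermediate
14 | {[(5R)-2,6,6-trimethyl-5-(3-methylbut-2-en-1-yl)cyclohex-1-en-1-yl]methyl}(triphenyl)phosphonium bromide | CC(C)=CC[C@H]1CCC(C)=C(C[P+](c2ccccc2)(c2ccccc2)c2ccccc2)C1(C)C.[Br-] | intermediate
15 | 2-[(1S)-3-(hydroxymethyl)-2,2,4-trimethylcyclohex-3-en-1-yl]acetaldehyde | O=CC[C@@H]1CCC(C)=C(CO)C1(C)C | intermediate
16 | methyl(triphenyl)phosphonium bromide | C[P+](c1ccccc1)(c1ccccc1)c1ccccc1.[Br-] | starting material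
17 | [(5S)-2,6,6-trimethyl-5-(prop-2-en-1-yl)cyclohex-1-en-1-yl]methanol | C=CC[C@@H]1CCC(C)=C(CO)C1(C)C | intermediate
18 | 2-methylidenepropane-1,3-diyl diacetate | CC(=O)OCC(=C)COC(C)=O | starting material
19 | 2-{2-[(1S)-3-(hydroxymethyl)-2,2,4-trimethylcyclohex-3-en-1-yl]ethylidene}propane-1,3-diyl diacetate | CC(=O)OCC(COC(C)=O)=CC[C@@H]1CCC(C)=C(CO)C1(C)C | intermediate
20 | 2-{2-[(1S)-3-(bromomethyl)-2,2,4-trimethylcyclohex-3-en-1-yl]ethylidene}propane-1,3-diyl diacetate | CC(=O)OCC(COC(C)=O)=CC[C@@H]1CCC(C)=C(CBr)C1(C)C | intermediate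
21 | ({(5S)-5-[4-acetoxy-3-(acetoxymethyl)but-2-en-1-yl]-2,6,6-trimethylcyclohex-1-en-1-yl}methyl)(triphenyl)phosphonium bromide | CC(=O)OCC(COC(C)=O)=CC[C@@H]1CCC(C)=C(C[P+](c2ccccc2)(c2ccccc2)c2ccccc2)C1(C)C.[Br-] | intermediate
22 | crocetindialdehyde, (2E,4E,6E,8E,10E,12E,14E)-2,6,11,15-tetramethylhexadeca-2,4,6,8,10,12,14-heptaenedial | O=C/C(C)=C/C=C/C(C)=C/C=C/C=C(C)/C=C/C=C(C)/C=O | starting material
23 | (2R)-2-(3-methylbut-2-en-1-yl)-8'-apo-β-caroten-8'-al (all-E) | CC(C)=CC[C@H]1CCC(C)=C(/C=C/C(C)=C/C=C/C(C)=C/C=C/C=C(C)/C=C/C=C(C)/C=O)C1(C)C | intermediate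
24 | (2R,2'S)-2'-[4-acetoxy-3-(acetoxymethyl)but-2-en-1-yl]-2-(3-methylbut-2-en-1-yl)-β,β-carotene (all-E) | CC(C)=CC[C@H]1CCC(C)=C(/C=C/C(C)=C/C=C/C(C)=C/C=C/C=C(C)/C=C/C=C(C)/C=C/C2=C(C)CC[C@@H](CC=C(COC(C)=O)COC(C)=O)C2(C)C)C1(C)C | intermediate
25 | (2R,2'S)-2'-[4-hydroxy-3-(hydroxymethyl)but-2-en-1-yl]-2-(3-methylbut-2-en-1-yl)-β,β-carotene (all-E) | CC(C)=CC[C@H]1CCC(C)=C(/C=C/C(C)=C/C=C/C(C)=C/C=C/C=C(C)/C=C/C=C(C)/C=C/C2=C(C)CC[C@@H](CC=C(CO)CO)C2(C)C)C1(C)C | target

Total step count: 14. Longest linear sequence: 10 steps (steps 1, 2, 3, 4, 5, 6, 7, 8, 13, 14; the ring B branch through steps 9 to 12 is equally long).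

Steps most likely to fail

Step 1. The enamine may be acylated directly at its CH2 carbon instead of passing through N-acylation and sigmatropic transfer, which would give the wrong connectivity, or the ketene may fail to acylate the hindered methine carbon and oligomerise. The fallback sets out from 1 and keeps the same two bond formations with an aldehyde acceptor. Enamine 3 (from 1 and pyrrolidine) adds to methacrolein in an enamine Michael addition, and on aqueous acid work-up the keto aldehyde closes by intramolecular aldol reaction from the isopropyl carbon to 3-hydroxy-2,2,4-trimethylcyclohexan-1-one F1. Oxidation of the carbinol with Dess–Martin periodinane in CH2Cl2 comes back to the route at 4.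

Step 6 (step 9 is its mirror image and shares the risk). Iminium formation or hydride transfer at the β-carbon next to the quaternary centre may be slow, so that a background pathway or migration of the double bond out of conjugation lowers the facial selectivity. The fallback sets out from 8. Copper hydride conjugate reduction of the (E)-unsaturated nitrile (Cu(OAc)2, the appropriate enantiomer of a Josiphos-type ferrocenyl bisphosphine, polymethylhydrosiloxane, t-BuOH, toluene, rt) should give methyl (5R)-5-(cyanomethyl)-2,6,6-trimethylcyclohex-1-ene-1-carboxylate F2, the hindered tetrasubstituted enoate being left alone. Reduction of F2 with i-Bu2AlH as in step 5 comes back to the route at 10.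

Step 11. Turnover of the ruthenium carbene with the 1,1-disubstituted diacetate may be poor, with homodimerisation of 17 and double-bond migration taking over. The fallback sets out from 15 and builds the side chain by condensation:
- Knoevenagel condensation of 15 with dimethyl malonate (piperidine, AcOH, toluene) gives dimethyl 2-{2-[(1S)-3-(hydroxymethyl)-2,2,4-trimethylcyclohex-3-en-1-yl]ethylidene}propanedioate F3.
- i-Bu2AlH reduces both esters to 2-{2-[(1S)-3-(hydroxymethyl)-2,2,4-trimethylcyclohex-3-en-1-yl]ethylidene}propane-1,3-diol F4.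
- 2,2-Dimethoxypropane with pyridinium p-toluenesulfonate protects the 1,3-diol as {(5S)-5-[2-(2,2-dimethyl-1,3-dioxan-5-ylidene)ethyl]-2,6,6-trimethylcyclohex-1-en-1-yl}methanol F5.
- CBr4 and PPh3 convert F5 into ({(5S)-5-[2-(2,2-dimethyl-1,3-dioxan-5-ylidene)ethyl]-2,6,6-trimethylcyclohex-1-en-1-yl}methyl)(triphenyl)phosphonium bromide F6.
- Wittig reaction of F6 with 23 (NaOMe, CH2Cl2/MeOH) gives the (2R,2'S)-carotenoid acetonide F7.
- Pyridinium p-toluenesulfonate in MeOH removes the acetonide and comes back to the route at 25.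

Further compounds
F1 | step 1 | 3-hydroxy-2,2,4-trimethylcyclohexan-1-one | CC1CCC(=O)C(C)(C)C1O
F2 | step 6 | methyl (5R)-5-(cyanomethyl)-2,6,6-trimethylcyclohex-1-ene-1-carboxylate | N#CC[C@H]1CCC(C)=C(C(=O)OC)C1(C)C
F3 | step 11 | dimethyl 2-{2-[(1S)-3-(hydroxymethyl)-2,2,4-trimethylcyclohex-3-en-1-yl]ethylidene}propanedioate | COC(=O)C(C(=O)OC)=CC[C@@H]1CCC(C)=C(CO)C1(C)C
F4 | step 11 | 2-{2-[(1S)-3-(hydroxymethyl)-2,2,4-trimethylcyclohex-3-en-1-yl]ethylidene}propane-1,3-diol | OCC(CO)=CC[C@@H]1CCC(C)=C(CO)C1(C)C
F5 | step 11 | {(5S)-5-[2-(2,2-dimethyl-1,3-dioxan-5-ylidene)ethyl]-2,6,6-trimethylcyclohex-1-en-1-yl}methanol | CC1(C)OCC(=CC[C@@H]2CCC(C)=C(CO)C2(C)C)CO1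
F6 | step 11 | ({(5S)-5-[2-(2,2-dimethyl-1,3-dioxan-5-ylidene)ethyl]-2,6,6-trimethylcyclohex-1-en-1-yl}methyl)(triphenyl)phosphonium bromide | CC1(C)OCC(=CC[C@@H]2CCC(C)=C(C[P+](c3ccccc3)(c3ccccc3)c3ccccc3)C2(C)C)CO1.[Br-]
F7 | step 11 | (2R,2'S)-2'-[2-(2,2-dimethyl-1,3-dioxan-5-ylidene)ethyl]-2-(3-methylbut-2-en-1-yl)-β,β-carotene (all-E) | CC(C)=CC[C@H]1CCC(C)=C(/C=C/C(C)=C/C=C/C(C)=C/C=C/C=C(C)/C=C/C=C(C)/C=C/C2=C(C)CC[C@@H](CC=C3COC(C)(C)OC3)C2(C)C)C1(C)C
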